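**Retrosynthetic overview**

- Feature: in the benzofuran core, C2 is bonded only to O1, C3 and C1' of ring B (the 4-hydroxy-2-methoxyphenyl group), and C3 carries a single carbon at the carbonyl oxidation level. C2 can therefore be inserted as a ring-B benzylidene carbon between the ring-A phenol oxygen and an ester-bearing C3.
- Late stage: C3–CHO from C3–CO2Et (reduction, then oxidation); 6-OMe by methylating the less hindered of the two ring-A hydroxyls; furan C2=C3 from a trans-2,3-dihydrofuran by selenoxide elimination.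
- Key disconnection: O1–C2 and C2–C3 are made together by a (4+1) annulation of a ring-A o-quinone methide (ester on the methide carbon) with a ring-B benzyl sulfonium ylide.
- Fragments: the ring-A phenol, 3,5-bis(MOM)-4-prenylphenol (from phloroglucinol), has a mirror plane through O–C1 and C4, so ethyl glyoxylate can only enter at one kind of ortho carbon; the ring-B sulfonium salt comes from 4-hydroxy-2-methoxybenzaldehyde.
- Ring order: rings A and B are bought as arenes; the furan ring is the only ring formed (step 11) and is aromatized in step 13.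

Key step: step 11

Remark: benzofuran numbering is used for the target (O1, C2 aryl, C3 CHO, C4 OH, C5 prenyl, C6 OMe). Prenyl = 3-methylbut-2-enyl, MOM = methoxymethyl, pivalate = 2,2-dimethylpropanoate. Compounds 10 and 11 are racemates, 17 has undefined alkene geometry, 19 is a diastereomer mixture and 22 is a mixture at selenium. The target has no stereocentre; the two centres made in step 11 are erased in step 13.

**Route**

Step 1
Reactants: 1 phloroglucinol
Product: 2 3,5-bis(methoxymethoxy)phenol
Conditions: MOMCl (2.0 equiv), i-Pr2NEt (2.2 equiv), DMF, 0 °C to rt; chromatography (mono- and tris-ethers recycled)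
Reagents that add atoms: chloromethyl methyl ether, COCCl
Why: O-alkylation of the phenol with an alpha-chloro ether (Williamson type) is statistical here, but with two equivalents the bis-ether should be the main component and differs enough in polarity from the mono- and tris-ethers to be separated.

Step 2
Reactants: 2 3,5-bis(methoxymethoxy)phenol
Product: 3 [3,5-bis(methoxymethoxy)phenoxy]triisopropylsilane
Conditions: TIPSCl, imidazole, DMF, rt
Reagents that add atoms: chlorotriisopropylsilane, CC(C)[Si](Cl)(C(C)C)C(C)C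
Why: Imidazole-assisted silylation masks the acidic OH, and the bulky TIPS group later shields its two flanking ring positions from the base.

Step 3
Reactants: 3 [3,5-bis(methoxymethoxy)phenoxy]triisopropylsilane; 4 prenyl bromide
Product: 6 [3,5-bis(methoxymethoxy)-4-(3-methylbut-2-enyl)phenoxy]triisopropylsilane, via aryllithium 5 (not isolated)
Conditions: n-BuLi (1.2 equiv), THF, 0 °C, 1 h; then 4 (1.5 equiv), −78 °C to rt
Reagents that add atoms: none
Why: Directed ortho-metalation removes the C–H flanked and chelated by both MOM ethers (the TIPS ether is a poor director and blocks its neighbours), and the aryllithium alkylates prenyl bromide at the primary carbon by SN2.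

Step 4
Reactants: 6 [3,5-bis(methoxymethoxy)-4-(3-methylbut-2-enyl)phenoxy]triisopropylsilane
Product: 7 3,5-bis(methoxymethoxy)-4-(3-methylbut-2-enyl)phenol
Conditions: Bu4NF (1.1 equiv), THF, 0 °C
Reagents that add atoms: none
Why: Fluoride-mediated Si–O cleavage is driven by the Si–F bond and leaves the MOM acetals and the prenyl alkene untouched.

Step 5
Reactants: 7 3,5-bis(methoxymethoxy)-4-(3-methylbut-2-enyl)phenol; 8 ethyl glyoxylate
Product: 10 ethyl 2-hydroxy-2-[6-hydroxy-2,4-bis(methoxymethoxy)-3-(3-methylbut-2-enyl)phenyl]acetate (racemic), via bromomagnesium phenoxide 9 (not isolated)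
Conditions: EtMgBr (1.0 equiv), CH2Cl2, 0 °C; then 8 (1.2 equiv, freshly distilled), −20 °C to rt; aqueous quench
Reagents that add atoms: none
Why: In this Casiraghi-type ortho-hydroxyalkylation the magnesium phenoxide binds the aldehyde and delivers it to the ortho carbon through a cyclic transition state; the two ortho carbons of 7 are equivalent and no para position is free, so one constitutional isomer is expected, and the racemic carbinol centre is destroyed in step 11.

Step 6
Reactants: 10 ethyl 2-hydroxy-2-[6-hydroxy-2,4-bis(methoxymethoxy)-3-(3-methylbut-2-enyl)phenyl]acetate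
Product: 11 ethyl 2-[6-hydroxy-2,4-bis(methoxymethoxy)-3-(3-methylbut-2-enyl)phenyl]-2-(4-methylphenylsulfonyl)acetate (racemic)
Conditions: p-TolSO2H (2 equiv), MgSO4, CH2Cl2, 0 °C to rt
Reagents that add atoms: p-toluenesulfinic acid, Cc1ccc(S(=O)O)cc1
Why: The benzylic carbinol sits ortho to OH and ortho/para to two alkoxy donors, so the mild sulfinic acid should ionize it to an o-quinone-methide-like cation that the sulfinate captures at sulfur (dehydrative SN1-type sulfonylation); the acid is too weak to strip aryl MOM ethers quickly in an aprotic solvent.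

Step 7
Reactants: 12 4-hydroxy-2-methoxybenzaldehyde
Product: 13 4-formyl-3-methoxyphenyl pivalate
Conditions: PivCl, Et3N, DMAP (cat.), CH2Cl2, 0 °C to rt
Reagents that add atoms: pivaloyl chloride, CC(C)(C)C(=O)Cl
Why: Base-mediated O-acylation gives a hindered aryl ester that has no alpha-hydrogen, resists carbonate bases and mild acid, and can be removed by hydride at the end.

Step 8
Reactants: 13 4-formyl-3-methoxyphenyl pivalate
Product: 14 4-(hydroxymethyl)-3-methoxyphenyl pivalate
Conditions: NaBH4, THF–MeOH (10:1), 0 °C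
Reagents that add atoms: none
Why: Borohydride reduces the aldehyde chemoselectively; the hindered aryl pivalate is not attacked at 0 °C.

Step 9
Reactants: 14 4-(hydroxymethyl)-3-methoxyphenyl pivalate
Product: 15 4-(bromomethyl)-3-methoxyphenyl pivalate
Conditions: PBr3 (0.4 equiv), Et2O, 0 °C
Reagents that add atoms: phosphorus tribromide, BrP(Br)Br
Why: The benzylic alcohol is converted via its phosphite ester, which bromide displaces (SN2) readily at an electron-rich benzylic carbon.

Step 10
Reactants: 15 4-(bromomethyl)-3-methoxyphenyl pivalate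
Product: 16 (2-methoxy-4-pivaloyloxybenzyl)dimethylsulfonium bromide
Conditions: Me2S (3 equiv), acetone, rt; salt filtered and used fresh
Reagents that add atoms: dimethyl sulfide, CSC
Why: S-alkylation of the sulfide by the reactive benzylic bromide (SN2) gives a salt that precipitates from acetone, which drives the equilibrium.

Step 11
Reactants: 11 ethyl 2-[6-hydroxy-2,4-bis(methoxymethoxy)-3-(3-methylbut-2-enyl)phenyl]-2-(4-methylphenylsulfonyl)acetate; 16 (2-methoxy-4-pivaloyloxybenzyl)dimethylsulfonium bromide
Product: 20 ethyl rac-(2R,3R)-2-(2-methoxy-4-pivaloyloxyphenyl)-4,6-bis(methoxymethoxy)-5-(3-methylbut-2-enyl)-2,3-dihydrobenzofuran-3-carboxylate (trans), via o-quinone methide 17 (not isolated), via sulfonium ylide 18 (not isolated), via betaine 19 (not isolated)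
Conditions: 16 (1.5 equiv), Cs2CO3 (3 equiv), MeCN, 0 °C to rt
Reagents that add atoms: none
Why: Cs2CO3 deprotonates 11 and the phenoxide expels toluenesulfinate (1,4-elimination, E1cB) to give the ester-substituted o-quinone methide 17, while the same base converts 16 into the benzylic ylide 18. The ylide carbon adds to the exocyclic methide carbon (future C3), which rearomatizes ring A and gives betaine 19 with the C2–C3 bond in place. The phenoxide then displaces dimethyl sulfide at the benzylic carbon in a 5-exo-tet closure that forms O1–C2 and the dihydrofuran ring. The closest known reaction type is the formal (4+1) annulation of o-quinone methides released from 2-(1-tosylalkyl)phenols with sulfonium ylides, which gives trans-2,3-dihydrobenzofurans. The two new stereocentres (C2, C3) are controlled only relative to each other: closure goes through the betaine rotamer that keeps the aryl group and the ester apart, and the acidic C3–H lets any cis isomer epimerize to trans under the base, so the racemic trans product is expected. The step needs ylide C-attack at the methide carbon in preference to ylide rearrangement or self-alkylation; this is secured by the electrophilicity that the ester and the rearomatization give that carbon, by generating both partners in the same flask, and by the phenoxide sitting ortho to the new bond.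

Step 12
Reactants: 20 ethyl rac-(2R,3R)-2-(2-methoxy-4-pivaloyloxyphenyl)-4,6-bis(methoxymethoxy)-5-(3-methylbut-2-enyl)-2,3-dihydrobenzofuran-3-carboxylate
Product: 21 ethyl rac-(2S,3R)-2-(2-methoxy-4-pivaloyloxyphenyl)-4,6-bis(methoxymethoxy)-5-(3-methylbut-2-enyl)-3-(phenylselanyl)-2,3-dihydrobenzofuran-3-carboxylate (selenium trans to the C2 aryl group and cis to H-2)
Conditions: LiN(SiMe3)2 (1.2 equiv), THF, −78 °C; then PhSeBr (1.05 equiv), −78 °C, cold quench
Reagents that add atoms: benzeneselenenyl bromide, Br[Se]c1ccccc1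
Why: The base removes the C3–H (alpha to the ester and benzylic) and the lithium enolate is selenenylated from the face opposite the C2 aryl group (alpha-selenenylation of an ester enolate), which puts selenium cis to H-2 as the syn elimination requires; at −78 °C ring opening by loss of the O1 phenoxide should be slow because the C2–O1 bond lies near the nodal plane of the enolate (reverse of a 5-endo-trig closure), and one equivalent of PhSeBr is consumed by the enolate before it can add to the prenyl alkene.

Step 13
Reactants: 21 ethyl rac-(2S,3R)-2-(2-methoxy-4-pivaloyloxyphenyl)-4,6-bis(methoxymethoxy)-5-(3-methylbut-2-enyl)-3-(phenylselanyl)-2,3-dihydrobenzofuran-3-carboxylate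
Product: 23 ethyl 2-(2-methoxy-4-pivaloyloxyphenyl)-4,6-bis(methoxymethoxy)-5-(3-methylbut-2-enyl)benzofuran-3-carboxylate, via selenoxide 22 (not isolated)
Conditions: 30% aq. H2O2, pyridine, CH2Cl2, 0 °C to rt
Reagents that add atoms: none
Why: Oxidation at selenium and syn selenoxide elimination toward H-2, the only beta-hydrogen, is driven by aromatization of the furan; pyridine buffers the selenenic acid, and peroxide under these conditions spares the prenyl alkene that a quinone oxidant would attack at its benzylic-allylic CH2.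

Step 14
Reactants: 23 ethyl 2-(2-methoxy-4-pivaloyloxyphenyl)-4,6-bis(methoxymethoxy)-5-(3-methylbut-2-enyl)benzofuran-3-carboxylate
Product: 24 ethyl 4,6-dihydroxy-2-(2-methoxy-4-pivaloyloxyphenyl)-5-(3-methylbut-2-enyl)benzofuran-3-carboxylate
Conditions: 3 M aq. HCl, EtOH, 45 °C, monitored and stopped at full conversion
Reagents that add atoms: none
Why: Acid-catalysed acetal hydrolysis removes both MOM groups; ethanol matches the ester and prevents ester exchange, the hindered pivalate is slow to solvolyse, and the mild temperature limits acid cyclization of the prenyl group onto a neighbouring phenol.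

Step 15
Reactants: 24 ethyl 4,6-dihydroxy-2-(2-methoxy-4-pivaloyloxyphenyl)-5-(3-methylbut-2-enyl)benzofuran-3-carboxylate
Product: 25 ethyl 4-hydroxy-6-methoxy-2-(2-methoxy-4-pivaloyloxyphenyl)-5-(3-methylbut-2-enyl)benzofuran-3-carboxylate
Conditions: MeI (1.1 equiv), K2CO3 (1.2 equiv), acetone, rt
Reagents that add atoms: iodomethane, CI
Why: Williamson methylation should take the 6-OH, which has only the prenyl group and H-7 beside it, whereas the 4-OH is hydrogen-bonded to the C3 ester carbonyl and wedged between the prenyl group and that ester; the pivalate keeps the ring-B hydroxyl out of the reaction.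

Step 16
Reactants: 25 ethyl 4-hydroxy-6-methoxy-2-(2-methoxy-4-pivaloyloxyphenyl)-5-(3-methylbut-2-enyl)benzofuran-3-carboxylate
Product: 26 3-(hydroxymethyl)-2-(4-hydroxy-2-methoxyphenyl)-6-methoxy-5-(3-methylbut-2-enyl)benzofuran-4-ol
Conditions: i-Bu2AlH (6 equiv), THF, −78 to −20 °C; aq. potassium sodium tartrate; crude product used directly
Reagents that add atoms: none
Why: Excess aluminium hydride reduces the conjugated ethyl ester to the primary alcohol and cleaves the aryl pivalate reductively in the same operation, so no separate deprotection is needed.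

Step 17
Reactants: 26 3-(hydroxymethyl)-2-(4-hydroxy-2-methoxyphenyl)-6-methoxy-5-(3-methylbut-2-enyl)benzofuran-4-ol
Product: 27 4-hydroxy-2-(4-hydroxy-2-methoxyphenyl)-6-methoxy-5-(3-methylbut-2-enyl)benzofuran-3-carbaldehyde (target)
Conditions: activated MnO2 (15 equiv), EtOAc, rt
Reagents that add atoms: none
Why: MnO2 oxidizes the benzylic-type heteroaryl carbinol selectively to the aldehyde and should leave the free phenols and the prenyl alkene alone.

**Compound list**

1 | phloroglucinol | Oc1cc(O)cc(O)c1 | starting material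
2 | 3,5-bis(methoxymethoxy)phenol | COCOc1cc(O)cc(OCOC)c1 | intermediate
3 | [3,5-bis(methoxymethoxy)phenoxy]triisopropylsilane | COCOc1cc(OCOC)cc(O[Si](C(C)C)(C(C)C)C(C)C)c1 | intermediate
4 | prenyl bromide (1-bromo-3-methylbut-2-ene) | CC(C)=CCBr | starting material
5 | [2,6-bis(methoxymethoxy)-4-(triisopropylsilyloxy)phenyl]lithium | [Li]c1c(OCOC)cc(O[Si](C(C)C)(C(C)C)C(C)C)cc1OCOC | intermediate (not isolated)
6 | [3,5-bis(methoxymethoxy)-4-(3-methylbut-2-enyl)phenoxy]triisopropylsilane | COCOc1cc(O[Si](C(C)C)(C(C)C)C(C)C)cc(OCOC)c1CC=C(C)C | intermediate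
7 | 3,5-bis(methoxymethoxy)-4-(3-methylbut-2-enyl)phenol | COCOc1cc(O)cc(OCOC)c1CC=C(C)C | intermediate
8 | ethyl glyoxylate | CCOC(=O)C=O | starting material
9 | bromomagnesium 3,5-bis(methoxymethoxy)-4-(3-methylbut-2-enyl)phenoxide | COCOc1cc(O[Mg]Br)cc(OCOC)c1CC=C(C)C | intermediate (not isolated)
10 | ethyl 2-hydroxy-2-[6-hydroxy-2,4-bis(methoxymethoxy)-3-(3-methylbut-2-enyl)phenyl]acetate (racemic) | CCOC(=O)C(O)c1c(O)cc(OCOC)c(CC=C(C)C)c1OCOC | intermediate
11 | ethyl 2-[6-hydroxy-2,4-bis(methoxymethoxy)-3-(3-methylbut-2-enyl)phenyl]-2-(4-methylphenylsulfonyl)acetate (racemic) | CCOC(=O)C(c1c(O)cc(OCOC)c(CC=C(C)C)c1OCOC)S(=O)(=O)c1ccc(C)cc1 | intermediate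
12 | 4-hydroxy-2-methoxybenzaldehyde | O=Cc1ccc(O)cc1OC | starting material
13 | 4-formyl-3-methoxyphenyl pivalate | O=Cc1ccc(OC(=O)C(C)(C)C)cc1OC | intermediate
14 | 4-(hydroxymethyl)-3-methoxyphenyl pivalate | OCc1ccc(OC(=O)C(C)(C)C)cc1OC | intermediate
15 | 4-(bromomethyl)-3-methoxyphenyl pivalate | BrCc1ccc(OC(=O)C(C)(C)C)cc1OC | intermediate
16 | (2-methoxy-4-pivaloyloxybenzyl)dimethylsulfonium bromide | C[S+](C)Cc1ccc(OC(=O)C(C)(C)C)cc1OC.[Br-] | intermediate
17 | ethyl 2-[2,4-bis(methoxymethoxy)-3-(3-methylbut-2-enyl)-6-oxocyclohexa-2,4-dien-1-ylidene]acetate (o-quinone methide, alkene geometry undefined) | CCOC(=O)C=C1C(=O)C=C(OCOC)C(CC=C(C)C)=C1OCOC | intermediate (not isolated)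
18 | dimethylsulfonium (2-methoxy-4-pivaloyloxyphenyl)methylide | C[S+](C)[CH-]c1ccc(OC(=O)C(C)(C)C)cc1OC | intermediate (not isolated)
19 | betaine: 2-[2-(dimethylsulfonio)-1-ethoxycarbonyl-2-(2-methoxy-4-pivaloyloxyphenyl)ethyl]-3,5-bis(methoxymethoxy)-4-(3-methylbut-2-enyl)phenoxide (diastereomer mixture) | CCOC(=O)C(C(c1ccc(OC(=O)C(C)(C)C)cc1OC)[S+](C)C)c1c([O-])cc(OCOC)c(CC=C(C)C)c1OCOC | intermediate (not isolated)
20 | ethyl rac-(2R,3R)-2-(2-methoxy-4-pivaloyloxyphenyl)-4,6-bis(methoxymethoxy)-5-(3-methylbut-2-enyl)-2,3-dihydrobenzofuran-3-carboxylate (trans; one enantiomer drawn) | CCOC(=O)[C@H]1[C@H](c2ccc(OC(=O)C(C)(C)C)cc2OC)Oc2cc(OCOC)c(CC=C(C)C)c(OCOC)c12 | intermediate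
21 | ethyl rac-(2S,3R)-2-(2-methoxy-4-pivaloyloxyphenyl)-4,6-bis(methoxymethoxy)-5-(3-methylbut-2-enyl)-3-(phenylselanyl)-2,3-dihydrobenzofuran-3-carboxylate (Se cis to H-2; one enantiomer drawn) | CCOC(=O)[C@]1([Se]c3ccccc3)[C@H](c2ccc(OC(=O)C(C)(C)C)cc2OC)Oc2cc(OCOC)c(CC=C(C)C)c(OCOC)c12 | intermediate
22 | selenoxide of 21 (mixture at selenium) | CCOC(=O)[C@]1([Se](=O)c3ccccc3)[C@H](c2ccc(OC(=O)C(C)(C)C)cc2OC)Oc2cc(OCOC)c(CC=C(C)C)c(OCOC)c12 | intermediate (not isolated)
23 | ethyl 2-(2-methoxy-4-pivaloyloxyphenyl)-4,6-bis(methoxymethoxy)-5-(3-methylbut-2-enyl)benzofuran-3-carboxylate | CCOC(=O)c1c(-c2ccc(OC(=O)C(C)(C)C)cc2OC)oc2cc(OCOC)c(CC=C(C)C)c(OCOC)c12 | intermediate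
24 | ethyl 4,6-dihydroxy-2-(2-methoxy-4-pivaloyloxyphenyl)-5-(3-methylbut-2-enyl)benzofuran-3-carboxylate | CCOC(=O)c1c(-c2ccc(OC(=O)C(C)(C)C)cc2OC)oc2cc(O)c(CC=C(C)C)c(O)c12 | intermediate
25 | ethyl 4-hydroxy-6-methoxy-2-(2-methoxy-4-pivaloyloxyphenyl)-5-(3-methylbut-2-enyl)benzofuran-3-carboxylate | CCOC(=O)c1c(-c2ccc(OC(=O)C(C)(C)C)cc2OC)oc2cc(OC)c(CC=C(C)C)c(O)c12 | intermediate
26 | 3-(hydroxymethyl)-2-(4-hydroxy-2-methoxyphenyl)-6-methoxy-5-(3-methylbut-2-enyl)benzofuran-4-ol | OCc1c(-c2ccc(O)cc2OC)oc2cc(OC)c(CC=C(C)C)c(O)c12 | intermediate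
27 | 4-hydroxy-2-(4-hydroxy-2-methoxyphenyl)-6-methoxy-5-(3-methylbut-2-enyl)benzofuran-3-carbaldehyde | O=Cc1c(-c2ccc(O)cc2OC)oc2cc(OC)c(CC=C(C)C)c(O)c12 | target

**Step count**

Total: 17 steps. Longest linear sequence: 13 steps (steps 1–6 and 11–17, from phloroglucinol); the ring-B branch (steps 7–10) has 4 steps.

**Steps most likely to fail**

1. Step 11 (key annulation). The C–H between ester and sulfone in 11 is more acidic than the phenol, so the substrate may rest as a stabilized carbanion and release the quinone methide only slowly. Meanwhile the phenoxide can close onto the ethyl ester (lactonization), or the benzylic ylide can be lost by sigmatropic rearrangement or self-alkylation before it meets the methide.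
Fallback (sets out from 7 and 13, comes back at 23, so steps 12 and 13 fall away): the furan ring is built by alkyne oxypalladation with carbonylation instead.
   - Iodination of 7 at one of its two equivalent ortho carbons (N-iodosuccinimide, CH2Cl2, −20 °C) should give 2-iodo-3,5-bis(methoxymethoxy)-4-(3-methylbut-2-enyl)phenol F1.
   - Aldehyde 13 is homologated with lithiated trimethylsilyldiazomethane (TMSCHN2, LiN(i-Pr)2, THF, −78 °C to rt, Colvin rearrangement) to 4-ethynyl-3-methoxyphenyl pivalate F2.
   - Sonogashira coupling of F1 with F2 (PdCl2(PPh3)2, CuI, Et3N, THF, rt) gives 4-{[6-hydroxy-2,4-bis(methoxymethoxy)-3-(3-methylbut-2-enyl)phenyl]ethynyl}-3-methoxyphenyl pivalate F3.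
   - Cyclization–ethoxycarbonylation of F3 (PdCl2 cat., CuCl2, NaOAc, CO 1 atm, EtOH, rt) closes O1–C2 by 5-endo-dig attack of the phenol on the alkyne held by divalent palladium; CO insertion at C3 and ethanolysis then deliver 23.

2. Step 6 (sulfinate installation). Under the acid, MOM groups may be lost, the phenol may lactonize onto the ester, or the benzylic cation may alkylate the free ring carbon of a second molecule faster than sulfinate captures it.
Fallback (sets out from 10, comes back at 20): the quinone methide is released under base only, by a carbonate-transfer cascade.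
   - Boc2O with catalytic DMAP and i-Pr2NEt (CH2Cl2, 0 °C) acylates the phenol of 10 to ethyl 2-[6-(tert-butoxycarbonyloxy)-2,4-bis(methoxymethoxy)-3-(3-methylbut-2-enyl)phenyl]-2-hydroxyacetate F4.
   - F4 is used in place of 11 under the conditions of step 11. The base moves the carbonate to the benzylic oxygen through a six-membered transition state, giving cesium 2-[1-(tert-butoxycarbonyloxy)-2-ethoxy-2-oxoethyl]-3,5-bis(methoxymethoxy)-4-(3-methylbut-2-enyl)phenoxide F5.
   - F5 loses tert-butyl carbonate by 1,4-elimination to the same quinone methide 17, which the ylide 18 converts into 20.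

3. Step 15 (site-selective methylation). Discrimination between the two ring-A hydroxyls may be poor, giving methylation at O4 or at both oxygens.
Fallback (sets out from 24, comes back at 27): both oxygens are methylated and the one next to the aldehyde is unmasked by chelation.
   - Exhaustive methylation of 24 (MeI excess, K2CO3, DMF) gives ethyl 4,6-dimethoxy-2-(2-methoxy-4-pivaloyloxyphenyl)-5-(3-methylbut-2-enyl)benzofuran-3-carboxylate F6.
   - i-Bu2AlH as in step 16 gives 4-[3-(hydroxymethyl)-4,6-dimethoxy-5-(3-methylbut-2-enyl)benzofuran-2-yl]-3-methoxyphenol F7.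
   - MnO2 as in step 17 gives 2-(4-hydroxy-2-methoxyphenyl)-4,6-dimethoxy-5-(3-methylbut-2-enyl)benzofuran-3-carbaldehyde F8.
   - BCl3 (CH2Cl2, −78 °C) chelates between the aldehyde oxygen and the neighbouring 4-methoxy oxygen and cleaves only that methyl ether, giving 27.

**Further compounds**

F1 | step 11 | 2-iodo-3,5-bis(methoxymethoxy)-4-(3-methylbut-2-enyl)phenol | COCOc1cc(O)c(I)c(OCOC)c1CC=C(C)C
F2 | step 11 | 4-ethynyl-3-methoxyphenyl pivalate | C#Cc1ccc(OC(=O)C(C)(C)C)cc1OC
F3 | step 11 | 4-{[6-hydroxy-2,4-bis(methoxymethoxy)-3-(3-methylbut-2-enyl)phenyl]ethynyl}-3-methoxyphenyl pivalate | COCOc1cc(O)c(C#Cc2ccc(OC(=O)C(C)(C)C)cc2OC)c(OCOC)c1CC=C(C)C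
F4 | step 6 | ethyl 2-[6-(tert-butoxycarbonyloxy)-2,4-bis(methoxymethoxy)-3-(3-methylbut-2-enyl)phenyl]-2-hydroxyacetate | CCOC(=O)C(O)c1c(OC(=O)OC(C)(C)C)cc(OCOC)c(CC=C(C)C)c1OCOC
F5 | step 6 | cesium 2-[1-(tert-butoxycarbonyloxy)-2-ethoxy-2-oxoethyl]-3,5-bis(methoxymethoxy)-4-(3-methylbut-2-enyl)phenoxide | CCOC(=O)C(OC(=O)OC(C)(C)C)c1c([O-])cc(OCOC)c(CC=C(C)C)c1OCOC.[Cs+]
F6 | step 15 | ethyl 4,6-dimethoxy-2-(2-methoxy-4-pivaloyloxyphenyl)-5-(3-methylbut-2-enyl)benzofuran-3-carboxylate | CCOC(=O)c1c(-c2ccc(OC(=O)C(C)(C)C)cc2OC)oc2cc(OC)c(CC=C(C)C)c(OC)c12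
F7 | step 15 | 4-[3-(hydroxymethyl)-4,6-dimethoxy-5-(3-methylbut-2-enyl)benzofuran-2-yl]-3-methoxyphenol | OCc1c(-c2ccc(O)cc2OC)oc2cc(OC)c(CC=C(C)C)c(OC)c12
F8 | step 15 | 2-(4-hydroxy-2-methoxyphenyl)-4,6-dimethoxy-5-(3-methylbut-2-enyl)benzofuran-3-carbaldehyde | O=Cc1c(-c2ccc(O)cc2OC)oc2cc(OC)c(CC=C(C)C)c(OC)c12
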